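**Plan**

Numbering (daucane): C1 = quaternary ring-fusion carbon, C4 = carbinol carbon with the isopropyl group, C5 = ring-fusion CH, C6 = acyloxy carbon, C8=C9 = ring alkene. Ring A = cyclopentane, ring B = cycloheptene, β = face of the C1 methyl group.
Cuts: vanilloyl–O6, then C8=C9 (ring-closing metathesis), C6–C7 (acyl substitution), and C4–C5 together with a temporary O4–C6 bond. Behind that, a C4–C6 bond is re-made to reach a p-menthane ring, and C1–C10 is cut.
Enabling feature: O4 and C6 stand cis on ring A and 1,3 to each other across C5. With C6 at the acid level, O4–C4–C5–C6 is therefore a cis-fused 2-oxetanone that one aldol-lactonization of an open keto acid can build.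
Forward: the menthone ring (C1–C2–C3–C4–C6–C5) takes up allyl at C1, is opened between C4 and C6, and is closed again between C4 and C5 (ring A plus β-lactone). The lactone strain pays for the acylation at C6, ring B closes last, then the ester is set.
Stereochemistry: C1 comes from the isopropyl-bearing centre of (−)-menthone (axial conjugate allylation). C4 and C5 come from the chiral isothiourea and the forced cis-fusion of the lactone. C6 comes from hydride delivery directed by O4–H.

Key step: step 6

Assumption: (R)-HBTM is taken as the catalyst enantiomer that leaves the Si face of the C5 enolate open; if the sense is the opposite one, (S)-HBTM is used and nothing else changes.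

**Step 1**
Reactants: 1 (−)-menthone
Product: 2 {[(3R,6S)-6-isopropyl-3-methylcyclohex-1-en-1-yl]oxy}trimethylsilane
Conditions: LiN(iPr)2, THF, −78 °C; then Me3SiCl, −78 → 0 °C
Reagents that add atoms: chlorotrimethylsilane, C[Si](C)(C)Cl
Why: Kinetic deprotonation of the less hindered CH2 by the bulky amide followed by O-silylation (regioselective silyl enol ether formation) should leave the isopropyl-bearing stereocentre untouched.

**Step 2**
Reactants: 2 silyl enol ether
Product: 3 (S)-(+)-piperitone, (6S)-6-isopropyl-3-methylcyclohex-2-en-1-one
Conditions: Pd(OAc)2 (10 mol %), O2 (1 atm), DMSO, 25 °C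
Reagents that add atoms: none
Why: In this Saegusa–Ito oxidation, divalent palladium adds to the enol ether and β-hydride elimination from the methyl-bearing carbon gives the enone, which erases the methyl stereocentre and keeps the (S) centre next to the carbonyl group under base-free conditions.

**Step 3**
Reactants: 3 (S)-piperitone
Product: 4 (3R,6S)-3-allyl-6-isopropyl-3-methylcyclohexan-1-one (allyl cis to isopropyl)
Conditions: allyltrimethylsilane, TiCl4, CH2Cl2, −78 °C; then H2O
Reagents that add atoms: allyltrimethylsilane, C=CC[Si](C)(C)C
Why: In this Hosomi–Sakurai conjugate allylation, antiparallel (axial) attack on the half-chair that carries the isopropyl group pseudo-equatorial should place allyl cis to isopropyl and set quaternary C1 as R, and the C1 epimer is a diastereomer that chromatography removes.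

**Step 4**
Reactants: 4 allyl ketone
Product: 5 (4R,7S)-4-allyl-7-isopropyl-4-methyloxepan-2-one
Conditions: (Me3SiO)2, Me3SiOTf (10 mol %), CH2Cl2, −40 → −20 °C
Reagents that add atoms: bis(trimethylsilyl) peroxide, C[Si](C)(C)OO[Si](C)(C)C
Why: In this Baeyer–Villiger oxidation the secondary, isopropyl-bearing C4 migrates in preference to the neopentyl CH2 and with retention, and the silyl peroxide does not epoxidize, so the allyl group should survive.

**Step 5**
Reactants: 5 ε-lactone
Product: 7 (3R)-3-allyl-3,7-dimethyl-6-oxooctanoic acid, via hydroxy acid 6 (not isolated)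
Conditions: LiOH, THF/H2O, 25 °C; HCl to pH 3, extraction; then Dess–Martin periodinane, CH2Cl2, 0 → 25 °C
Reagents that add atoms: lithium hydroxide, [Li+].[OH-]
Why: Saponification followed by Dess–Martin oxidation of the crude secondary alcohol completes the C4–C6 ring opening, turns C4 into the isopropyl ketone (its stereocentre has done its work), and touches neither C1 nor the alkene.

**Step 6**
Reactants: 7 (3R)-3-allyl-3,7-dimethyl-6-oxooctanoic acid
Product: 9 (1R,2R,5R)-2-allyl-5-isopropyl-2-methyl-6-oxabicyclo[3.2.0]heptan-7-one, via tosyl mixed anhydride 8 (not isolated)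
Conditions: p-TsCl, (R)-HBTM = (R)-2-phenyl-3,4-dihydro-2H-benzo[4,5]thiazolo[3,2-a]pyrimidine (20 mol %), LiCl, iPr2NEt, CH2Cl2, 23 °C, slow addition of 7
Reagents that add atoms: none
Why: TsCl turns 7 into mixed anhydride 8, the isothiourea is acylated, iPr2NEt deprotonates the acylammonium salt to a C5 ammonium enolate, this adds to the C4 ketone and the tertiary alkoxide expels the catalyst from C6, so that C4–C5 and O4–C6 form in one operation (nucleophile-catalysed aldol-lactonization, whose closest known form is the isothiourea-catalysed closure of 6-oxo acids to cyclopentane-fused β-lactones). Ring A closes in the 5-(enolexo)-exo-trig mode and the 2-oxetanone closes in the 4-exo-trig mode at the acyl carbon. The four-membered ring can only be cis-fused, which puts O4 and C6 on one face of ring A and the isopropyl group on the other, that is, the C4/C5 relative configuration of the target. The absolute sense (bond formation on the Si face of C5) should come from the phenyl group of the catalyst, held in place by the 1,5-O···S contact of the enolate, whereas C1, whose methyl and allyl arms are nearly isosteric, exerts only a small bias, and that bias (methyl rather than allyl on the concave face) is matched. The step needs chemoselective enolization, which is secured because only the activated carboxyl group is acidified enough for the amine base, so the isopropyl ketone stays the electrophile and the geminal substitution at C1 favours the folded conformer. Any enantiomer of 7 carried over from step 3 ends up as a diastereomeric lactone and is removed here.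

**Step 7**
Reactants: 9 bicyclic β-lactone
Product: 10 (1R,2R,5R)-5-allyl-2-hydroxy-2-isopropyl-N-methoxy-N,5-dimethylcyclopentane-1-carboxamide
Conditions: Me(MeO)NH·HCl, iPrMgCl, THF, −20 → 0 °C
Reagents that add atoms: N,O-dimethylhydroxylamine hydrochloride, CNOC.Cl
Why: Strain-driven acyl–oxygen cleavage of the β-lactone by the chloromagnesium amide (Weinreb amide formation) frees O4–H without touching a stereocentre, and the weakly Lewis-acidic medium should avoid ionization of the tertiary C4–O bond.

**Step 8**
Reactants: 10 Weinreb amide
Product: 11 1-[(1R,2R,5R)-5-allyl-2-hydroxy-2-isopropyl-5-methylcyclopentyl]-3-methylbut-3-en-1-one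
Conditions: 2-methylallylmagnesium chloride (3 equiv), THF, −78 → 0 °C; cold aq. NH4Cl
Reagents that add atoms: 2-methylallylmagnesium chloride, CC(=C)C[Mg]Cl
Why: In this Weinreb ketone synthesis the first equivalent deprotonates O4–H, the chelated tetrahedral intermediate blocks a second addition, and the cold neutral quench should keep the alkene out of conjugation and C5 unchanged.

**Step 9**
Reactants: 11 dienyl hydroxy ketone
Product: 12 (3R,3aR,8aR)-3-hydroxy-3-isopropyl-6,8a-dimethyl-2,3,3a,5,8,8a-hexahydroazulen-4(1H)-one (4β-hydroxydauc-8-en-6-one)
Conditions: second-generation Hoveyda–Grubbs catalyst (5 mol %), 1,4-benzoquinone (10 mol %), toluene (2 mM), 80 °C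
Reagents that add atoms: none
Why: In this ring-closing metathesis, ruthenium loads on the allyl group and closes onto the 1,1-disubstituted alkene to give the trisubstituted C8=C9 bond of ring B, the trans arms on ring A fit a seven-membered ring, benzoquinone suppresses hydride-induced alkene migration, and no stereocentre is formed.

**Step 10**
Reactants: 12 bicyclic hydroxy ketone
Product: 13 jaeschkeanadiol, (3R,3aS,4S,8aR)-3-isopropyl-6,8a-dimethyl-1,2,3,3a,4,5,8,8a-octahydroazulene-3,4-diol
Conditions: Me4NBH(OAc)3, MeCN/AcOH (1:1), −30 °C
Reagents that add atoms: none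
Why: In this Evans–Saksena reduction, acetate exchange at O4–H ties the borohydride to the β-face and hydride passes through a chair-like six-membered transition state to the face of C6 that is syn to O4 and the angular methyl group, which should give the 6α (S) alcohol that external hydride, coming from the open α-face, would not give.

**Step 11**
Reactants: 14 vanillic acid
Product: 15 4-acetoxy-3-methoxybenzoic acid
Conditions: Ac2O, pyridine, 25 °C; aqueous work-up
Reagents that add atoms: acetic anhydride, CC(=O)OC(C)=O
Why: Acetylation masks the phenol so that it cannot compete as a nucleophile in the esterification, and any mixed anhydride at the carboxyl group is hydrolysed on work-up.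

**Step 12**
Reactants: 13 jaeschkeanadiol; 15 4-acetoxy-3-methoxybenzoic acid
Product: 16 O-acetylteferin (jaeschkeanadiol 6-(4-acetoxy-3-methoxybenzoate))
Conditions: N,N'-dicyclohexylcarbodiimide, 4-(dimethylamino)pyridine (20 mol %), toluene, 60 °C
Reagents that add atoms: none
Why: The Steglich esterification acylates only the secondary O6–H because the tertiary O4–H is too hindered, and the C6–O bond is not broken, so its configuration is kept.

**Step 13**
Reactants: 16 O-acetylteferin
Product: 17 teferin
Conditions: pyrrolidine, CH2Cl2, 0 → 25 °C
Reagents that add atoms: none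
Why: Chemoselective aminolysis cleaves the activated aryl acetate far faster than the hindered secondary benzoate, which should free the phenol without acyl loss or migration.

**Compound list**

1 | (−)-menthone, (2S,5R)-2-isopropyl-5-methylcyclohexan-1-one | O=C1C[C@H](C)CC[C@H]1C(C)C | starting material
2 | {[(3R,6S)-6-isopropyl-3-methylcyclohex-1-en-1-yl]oxy}trimethylsilane | C[Si](C)(C)OC1=C[C@H](C)CC[C@H]1C(C)C | intermediate
3 | (S)-(+)-piperitone | O=C1C=C(C)CC[C@H]1C(C)C | intermediate
4 | (3R,6S)-3-allyl-6-isopropyl-3-methylcyclohexan-1-one | O=C1C[C@@](C)(CC=C)CC[C@H]1C(C)C | intermediate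
5 | (4R,7S)-4-allyl-7-isopropyl-4-methyloxepan-2-one | O=C1C[C@@](C)(CC=C)CC[C@@H](C(C)C)O1 | intermediate
6 | (3R,6S)-3-allyl-6-hydroxy-3,7-dimethyloctanoic acid | OC(=O)C[C@@](C)(CC=C)CC[C@H](O)C(C)C | intermediate
7 | (3R)-3-allyl-3,7-dimethyl-6-oxooctanoic acid | OC(=O)C[C@@](C)(CC=C)CCC(=O)C(C)C | intermediate
8 | (3R)-3-allyl-3,7-dimethyl-6-oxooctanoic p-toluenesulfonic anhydride | Cc1ccc(cc1)S(=O)(=O)OC(=O)C[C@@](C)(CC=C)CCC(=O)C(C)C | intermediate
9 | (1R,2R,5R)-2-allyl-5-isopropyl-2-methyl-6-oxabicyclo[3.2.0]heptan-7-one | O=C1O[C@@]2(C(C)C)CC[C@](C)(CC=C)[C@@H]12 | intermediate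
10 | (1R,2R,5R)-5-allyl-2-hydroxy-2-isopropyl-N-methoxy-N,5-dimethylcyclopentane-1-carboxamide | CON(C)C(=O)[C@H]1[C@](O)(C(C)C)CC[C@]1(C)CC=C | intermediate
11 | 1-[(1R,2R,5R)-5-allyl-2-hydroxy-2-isopropyl-5-methylcyclopentyl]-3-methylbut-3-en-1-one | CC(=C)CC(=O)[C@H]1[C@](O)(C(C)C)CC[C@]1(C)CC=C | intermediate
12 | (3R,3aR,8aR)-3-hydroxy-3-isopropyl-6,8a-dimethyl-2,3,3a,5,8,8a-hexahydroazulen-4(1H)-one | O=C1CC(C)=CC[C@@]2(C)CC[C@@](O)(C(C)C)[C@H]12 | intermediate
13 | jaeschkeanadiol | O[C@H]1CC(C)=CC[C@@]2(C)CC[C@@](O)(C(C)C)[C@H]12 | intermediate
14 | vanillic acid | COc1cc(C(=O)O)ccc1O | starting material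
15 | 4-acetoxy-3-methoxybenzoic acid | COc1cc(C(=O)O)ccc1OC(C)=O | intermediate
16 | O-acetylteferin | COc1cc(C(=O)O[C@H]2CC(C)=CC[C@@]3(C)CC[C@@](O)(C(C)C)[C@H]23)ccc1OC(C)=O | intermediate
17 | teferin | COc1cc(C(=O)O[C@H]2CC(C)=CC[C@@]3(C)CC[C@@](O)(C(C)C)[C@H]23)ccc1O | target

Total step count: 13. Longest linear sequence: 12 (steps 1–10, 12, 13).

**Steps most likely to fail**

**Step 6.** Addition of the ammonium enolate to the hindered isopropyl ketone may be slower than ketene formation and dimerization from 8. Catalyst control over a substrate whose own stereocentre gives little bias may also be eroded.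
The fallback sets out from 7 and returns at 10. Acid 7 is joined through its pivaloyl mixed anhydride to lithiated 4-benzyl-1,3-oxazolidin-2-one, whose enantiomer is selected for (1R,2R,5R)-10, to give the N-acyl oxazolidinone F1. TiCl4 and iPr2NEt in CH2Cl2 at −78 °C form the Z chlorotitanium enolate. This should close onto the titanium-bound ketone through a chelated chair (auxiliary-controlled aldol cyclization) to the β-hydroxy imide F2, with the benzyl group covering the Re face of C5 and the chelate holding O4 cis to C6. Me(MeO)NH·HCl and AlMe3 then displace the auxiliary and give 10.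

**Step 4.** Peroxide addition to the hindered carbonyl group may lag behind a Lewis-acid-induced Prins-type closure of the allyl group onto the activated ketone.
The fallback sets out from 4 and returns at 7. Ketone 4 is converted with Me3SiI and (Me3Si)2NH under equilibrating conditions into the tetrasubstituted silyl enol ether F3. Rubottom oxidation with mCPBA at −20 °C, where the enol ether outruns the terminal alkene, gives the tertiary α-hydroxy ketone F4 (either epimer serves). H5IO6 in aqueous THF cleaves the C4–C6 bond of the α-ketol and delivers keto acid 7 directly, so that 5 and 6 are bypassed.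

**Step 10.** Ligand exchange at the tertiary hydroxyl group may be too slow. Undirected hydride attack from the open α-face, or acid-induced migration of the C8=C9 bond into conjugation, could then compete.

**Further compounds**

F1 | step 6 | 4-benzyl-3-[(3R)-3-allyl-3,7-dimethyl-6-oxooctanoyl]-1,3-oxazolidin-2-one (the auxiliary, a single enantiomer, is drawn without its configuration here and in F2) | O=C1OCC(Cc2ccccc2)N1C(=O)C[C@@](C)(CC=C)CCC(=O)C(C)C
F2 | step 6 | 4-benzyl-3-{[(1R,2R,5R)-5-allyl-2-hydroxy-2-isopropyl-5-methylcyclopentyl]carbonyl}-1,3-oxazolidin-2-one | O=C1OCC(Cc2ccccc2)N1C(=O)[C@H]3[C@](O)(C(C)C)CC[C@]3(C)CC=C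
F3 | step 4 | {[(5R)-5-allyl-2-isopropyl-5-methylcyclohex-1-en-1-yl]oxy}trimethylsilane | C[Si](C)(C)OC1=C(C(C)C)CC[C@](C)(CC=C)C1
F4 | step 4 | (5R)-5-allyl-2-hydroxy-2-isopropyl-5-methylcyclohexan-1-one (both C2 epimers) | O=C1C[C@@](C)(CC=C)CCC1(O)C(C)C
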